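## Retrosynthetic overview
1. C7''–aryl bond: non-chelation (Felkin–Anh) addition of an aryl-titanium reagent to an (R)-2-aryloxypropanal. The lactate-derived C8'' sets C7'' (erythro).
2. C1–C8a bond: anodic dehydrogenative benzylic C–H / aryl C–H cyclisation of a dibenzylbutane. This closes the only ring that is built, and the neighbouring C2/C3 centres set C1.
3. C8''–O–C4' bond: SN2 inversion of O-tosyl ethyl (S)-lactate by one of the two homotopic phenols of C2-symmetric (−)-secoisolariciresinol, which supplies C2 and C3.
4. Both CH2OH groups become CH3 via mesylate and hydride. The same MsCl step makes the aryl mesylate that switches ring A off electrochemically.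
5. Ring order: all three arenes are bought, and the tetralin carbocycle is formed in step 3.

Assumption: (−)-secoisolariciresinol and silyl ether 8 are taken as catalogue items. The lignan must be the 2R,3R conifer-series enantiomer, made in bulk from spruce-knot hydroxymatairesinol, and not the (+)-form from flax.

## Route

**Step 1**
Reactants: 1, (−)-secoisolariciresinol; 2, ethyl (S)-2-(tosyloxy)propanoate
Product: 3, ethyl (R)-2-{4-[(2R,3R)-4-hydroxy-2-(hydroxymethyl)-3-(4-hydroxy-3-methoxybenzyl)butyl]-2-methoxyphenoxy}propanoate (mono-ether)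
Conditions: 2 (0.95 equiv), K2CO3 (1.0 equiv), MeCN, 60 °C, 16 h; recover and recycle 1
Reagents that add atoms: 2, ethyl (S)-2-(tosyloxy)propanoate, CCOC(=O)[C@H](C)OS(=O)(=O)c1ccc(C)cc1
Why: In this Williamson SN2, only the phenols are deprotonated by carbonate, the two phenols are homotopic so one mono-ether forms (statistical, about 45%), and clean inversion of the (S)-sulfonate gives the (R)-aryloxy centre C8''.

**Step 2**
Reactants: 3
Product: 4, tris-mesylate of 3 (two CH2OMs groups and the ring-A aryl OMs; 2R,3R and R unchanged)
Conditions: MsCl (4.5 equiv), Et3N (6 equiv), CH2Cl2, −10 → 0 °C, 1 h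
Reagents that add atoms: methanesulfonyl chloride, CS(=O)(=O)Cl
Why: Fast sulfene-type mesylation of both primary alcohols outruns tetrahydrofuran formation, and it also converts the remaining phenol into an electron-poor aryl mesylate without touching any stereocentre.

**Step 3 (key step)**
Reactants: 4
Product: 5, ethyl (R)-2-{2-methoxy-4-[(1S,2R,3R)-6-methoxy-7-(mesyloxy)-2,3-bis(mesyloxymethyl)-1,2,3,4-tetrahydronaphthalen-1-yl]phenoxy}propanoate (all-trans tetralin)
Conditions: carbon felt(+)|Pt(−), undivided cell, nBu4NBF4 (0.1 M), CH2Cl2/HFIP 4:1 (8 mM), controlled potential at the first wave (about +1.45 V vs Ag/AgCl), 2.1–2.3 F/mol, 0 °C, N2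
Reagents that add atoms: none
Why: Proposed new method: a potential-gated anodic dehydrogenative benzylic C(sp3)–H / aryl C(sp2)–H cyclisation, in which only dialkoxy ring B is oxidised because the aryl mesylate lifts ring A by an estimated ≥0.3 V and also suppresses the competing biaryl (dibenzocyclooctadiene) coupling; the radical cation then loses its only benzylic proton (C7'–H) to cathodically generated (CF3)2CHO−, the radical is oxidised again (ECE) to a p-alkoxybenzyl cation stabilised by HFIP, and ring A attacks para to its OMe through a chair-like transition state with the aryl and both CH2OMs groups equatorial, which sets C1 as S (1,2-trans) under control of the bought C2/C3 centres, while over-oxidation should be slow because the product C1–H lies near the plane of ring B; the closest known reaction types are anodic benzylic C–H amination/alkoxylation of p-alkylanisoles in HFIP, cation-pool benzylic arylation, and DDQ- or acid-mediated lignan cyclisations such as hydroxymatairesinol → conidendrin.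

**Step 4**
Reactants: 5
Product: 6, (R)-2-{2-methoxy-4-[(1S,2S,3R)-6-methoxy-7-(mesyloxy)-2,3-dimethyl-1,2,3,4-tetrahydronaphthalen-1-yl]phenoxy}propan-1-ol
Conditions: LiBHEt3 (8 equiv), THF, 0 °C → rt, 3 h
Reagents that add atoms: none
Why: SN2 hydride displacement of the two primary mesylates (the classical isolariciresinol bis-sulfonate → galbulin-type deoxygenation) and ester reduction occur together, aryl sulfonates are expected to tolerate hydride, and no stereocentre is involved (the C2 descriptor changes R→S only through CIP priorities).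

**Step 5**
Reactants: 6
Product: 7, (R)-2-{2-methoxy-4-[(1S,2S,3R)-6-methoxy-7-(mesyloxy)-2,3-dimethyl-1,2,3,4-tetrahydronaphthalen-1-yl]phenoxy}propanal
Conditions: Dess–Martin periodinane (1.3 equiv), NaHCO3, CH2Cl2, 0 °C → rt; used crude
Reagents that add atoms: none
Why: Buffered, base-free Dess–Martin oxidation gives the α-aryloxy aldehyde without epimerisation, and the mesylate keeps ring A from being oxidised as a phenol.

**Step 6**
Reactants: 7; 8, (4-bromo-2-methoxyphenoxy)(tert-butyl)dimethylsilane
Product: 9, (1S,2R)-1-[4-(TBSO)-3-methoxyphenyl]-2-{2-methoxy-4-[(1S,2S,3R)-6-methoxy-7-(mesyloxy)-2,3-dimethyl-1,2,3,4-tetrahydronaphthalen-1-yl]phenoxy}propan-1-ol (erythro)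
Conditions: 8 (2.2 equiv), n-BuLi (2.1 equiv), THF, −78 °C; ClTi(OiPr)3 (2.3 equiv), −78 → −40 °C; then 7, −78 → −20 °C
Reagents that add atoms: 8, COc1cc(Br)ccc1O[Si](C)(C)C(C)(C)C
Why: ArTi(OiPr)3 is weakly Lewis acidic and does not chelate, so it adds by the polar Felkin–Anh mode (anti to the C–OAr bond) to give the 1,2-anti (erythro, 7''S,8''R) alcohol under control of C8'', it is too weakly basic to enolise 7, and it leaves the aryl mesylate untouched.

**Step 7**
Reactants: 9
Product: 10, target (CID53359464)
Conditions: LDA (6 equiv), THF, −78 → 0 °C, 30 min; AcOH; then TBAF (3 equiv), 0 °C → rt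
Reagents that add atoms: none
Why: α-Deprotonation with sulfene loss (E1cB) frees the ring-A phenol from its mesylate under mild conditions, fluoride then removes the aryl TBS ether, and neither operation affects the five stereocentres or the benzylic alcohol.

## Compound list
1 | (−)-secoisolariciresinol, (2R,3R)-2,3-bis(4-hydroxy-3-methoxybenzyl)butane-1,4-diol | COc1cc(C[C@@H](CO)[C@H](CO)Cc2ccc(O)c(OC)c2)ccc1O | starting material
2 | ethyl (S)-2-(tosyloxy)propanoate | CCOC(=O)[C@H](C)OS(=O)(=O)c1ccc(C)cc1 | starting material
3 | mono-(R)-lactate ether of 1 | CCOC(=O)[C@@H](C)Oc1ccc(C[C@@H](CO)[C@H](CO)Cc2ccc(O)c(OC)c2)cc1OC | intermediate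
4 | tris-mesylate of 3 | CCOC(=O)[C@@H](C)Oc1ccc(C[C@@H](COS(C)(=O)=O)[C@H](COS(C)(=O)=O)Cc2ccc(OS(C)(=O)=O)c(OC)c2)cc1OC | intermediate
5 | all-trans (1S,2R,3R)-aryltetralin tris-mesylate ester | CCOC(=O)[C@@H](C)Oc1ccc([C@H]2c3cc(OS(C)(=O)=O)c(OC)cc3C[C@@H](COS(C)(=O)=O)[C@@H]2COS(C)(=O)=O)cc1OC | intermediate
6 | 7-O-mesylguaiacin 4'-O-[(R)-1-hydroxypropan-2-yl] ether | OC[C@@H](C)Oc1ccc([C@H]2c3cc(OS(C)(=O)=O)c(OC)cc3C[C@@H](C)[C@@H]2C)cc1OC | intermediate
7 | corresponding (R)-2-aryloxypropanal | O=C[C@@H](C)Oc1ccc([C@H]2c3cc(OS(C)(=O)=O)c(OC)cc3C[C@@H](C)[C@@H]2C)cc1OC | intermediate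
8 | (4-bromo-2-methoxyphenoxy)(tert-butyl)dimethylsilane | COc1cc(Br)ccc1O[Si](C)(C)C(C)(C)C | starting material
9 | erythro-(7''S,8''R) alcohol, 7-OMs / 4''-OTBS | COc1cc([C@H](O)[C@@H](C)Oc2ccc([C@H]3c4cc(OS(C)(=O)=O)c(OC)cc4C[C@@H](C)[C@@H]3C)cc2OC)ccc1O[Si](C)(C)C(C)(C)C | intermediate
10 | target, CID53359464 | COc1cc([C@H](O)[C@@H](C)Oc2ccc([C@H]3c4cc(O)c(OC)cc4C[C@@H](C)[C@@H]3C)cc2OC)ccc1O | target

## Summary
Total steps: 7. Longest linear sequence: 7 (1 → 10).

**Steps most likely to fail**
1. **Step 3 (proposed new anodic cyclisation).**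
   - Risks: over-oxidation to the dihydronaphthalene, E1 loss of C8'–H, or oxidation at the α-oxy C–H of the lactate.
   - Fallback (known chemistry): drop the electrolysis. Stoichiometric DDQ in CH2Cl2/AcOH abstracts the benzylic hydride of the dialkoxy ring to give the C7' acetate. A separate BF3·OEt2 or TFA Friedel–Crafts closure then follows, as in the hydroxymatairesinol → conidendrin manifold. This adds one step.
2. **Step 6 (diastereoselectivity and aldehyde integrity).**
   - Risks: a modest anti:syn ratio or partial racemisation of 7.
   - Fallback: deliver hydride to a ketone instead of aryl to an aldehyde. Oxidise the 9/epi-9 mixture to the α-aryloxy aryl ketone with DMP. Then reduce it under chelation control with Zn(BH4)2 in Et2O at −30 °C, where the guaiacyl ether oxygens chelate and the erythro alcohol results. This adds two steps.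
3. **Step 1 (statistical mono-alkylation and ee erosion).**
   - Risks: the yield is capped near 50%, and the ester can epimerise under base.
   - Fallback: install the ether later by Mitsunobu inversion.
     - Exhaustive mesylation of 1, then LiBHEt3, gives (8R,8'R)-dihydroguaiaretic acid bis(aryl mesylate).
     - One equivalent of LDA gives the mono-phenol, and the other fractions are recycled by re-mesylation.
     - DIAD/PPh3 with ethyl (S)-lactate then forms the ether, and the cyclisation is run on the dimethyl substrate.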